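**Numbering and locants.** Compounds 1–17 are defined in the steps and in the compound list and carry the same numbers throughout. Dihydrobenzofuran locants: O1, C2, C3, C3a, C4–C7, C7a. Chromanone (flavanone) locants: O1, C2, C3, C4, C4a, C5–C8, C8a. Ring A is the benzo ring of either bicycle.

## Analysis of the target

Gnetucleistol F (17) is a stilbenolignan built on a trans-2-aryl-3-(hydroxymethyl)-2,3-dihydrobenzofuran. Ring A carries a methoxy group at C7 and an (E)-3,5-dihydroxystyryl group at C5, and C2 carries a 4-hydroxy-3,5-dimethoxyphenyl (syringyl) ring. There are two contiguous stereocenters, C2 (R) and C3 (S), with the C2 aryl group and the C3 CH2OH group trans on the five-membered ring. C2 is a benzylic ether para to a free phenol, so the C2–O1 bond can open to a quinone methide under strong acid or strong base and is cleaved by hydrogenolysis. The stilbene double bond rules out hydrogenolytic deprotection, and the three free phenols are sensitive to oxidation and to the Lewis acids used for ether cleavage. The difficulty is absolute control of C2 and C3 on the heterocycle, combined with an end game that exposes three phenols and a primary alcohol without hydrogenation, strong acid or strong base. The feature that invites the key move is the atom pattern C7a–O1–C2(aryl)–C3(one-carbon group)–C3a. This is the skeleton of a flavanone (2-arylchroman-4-one) in which aryl carbon C4a has moved from the carbonyl carbon C4 to C3. The CH2OH carbon of 17 is then the former ketone carbon, and the only stereocenter that has to be made by a catalyst is C2.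

## Retrosynthetic reasoning

**17 to 16.** The four O–H groups of 17 are traced back to four carbonyl-bound oxygens: the C3 methyl ester and three aryl pivalates. One hydride reagent should reduce the ester and cleave the pivalates in a single operation, so the last step needs no hydrogenation and no Lewis acid. Pivalates are chosen because they are electron-withdrawing and acid-stable, which the key step requires.

**16 to 12 and 15.** The bond between C5 of ring A and the vinyl carbon is cut, with a Mizoroki–Heck reaction as the forward step. Cutting here splits off the resorcinol ring as styrene 15, makes the route convergent, and keeps the oxidisable stilbene out of the oxidative key step. The bromine of 12 sits para to O1, where the phenol of the starting material directs a brominating agent. Styrene 15 goes back through aldehyde 14 to 13 by acylation and methylenation.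

**12 to 8 (key disconnection).** The C3–C3a bond of 12 is reconnected as the C4–C4a bond of the (R)-flavanone 8, which is a retro-1,2-aryl shift with ring expansion from dihydrobenzofuran to chroman-4-one. Forward, a trivalent iodine oxidant in an orthoester medium turns the ketone into a ketal carrying a leaving group at C3. Aryl carbon C4a then migrates to C3 and the former carbonyl carbon becomes the ester carbon. The gain is that two stereocenters collapse to one, the ester carbon is already in place as the ketone, and the trans relationship follows from the mechanism. The forward reaction has to achieve migration of ring A rather than of the C2 aryl ring, and it must leave C2 untouched.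

**8 to 4 and 7.** The C2–aryl bond is cut, with a catalytic asymmetric conjugate addition of boronic acid 7 to chromone 4 as the forward step. This is the only place where absolute configuration is introduced, and it is set on a flat, achiral precursor.

**4 to 2 to 1, and 7 to 6 to 5.** Chromone 4 is opened at O1–C2 and C2–C3 to the bromo-hydroxyacetophenone 2 and a one-carbon amide acetal, and 2 comes from 1 by para-bromination. Boronic acid 7 comes from the commercial pinacol boronate 5 by acylation to 6 and removal of pinacol.

## Alternatives that were turned down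

**Alternative 1:** the textbook biomimetic disconnection of C3–C3a and O1–C2 in one oxidative step. Sinapyl alcohol (A1) and isorhapontigenin (A2) would be cross-coupled by a one-electron oxidant (a silver or iron salt, or a peroxidase). The phenoxyl radical of A1 would couple through its side-chain β-carbon with the carbon ortho to the phenol of A2, giving the quinone methide A3, which the neighbouring phenol would trap to close the ring. It was turned down for three reasons. The radical coupling step has no source of absolute stereocontrol, so 17 would be racemic. Two different phenoxyl radicals give a statistical mixture of homo- and cross-coupled products. A2 also has a resorcinol ring and a stilbene double bond that carry spin density, so coupling through those positions competes. The route is short but cannot deliver the single enantiomer without a resolution at the end.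

**Alternative 2:** disconnection of the C2–C3 bond by an intramolecular carbenoid C–H insertion. The aryldiazoacetate A4, with the syringyl-type benzyl ether on the ortho oxygen, would be cyclised by a chiral dirhodium tetracarboxylate; the carbenoid inserts into the benzylic C–H bond. It was turned down on step economy and stereochemistry. A4 needs a homologated arylacetic ester, a separately prepared benzyl halide, an etherification and a diazo transfer, roughly twice the number of steps needed to reach 8. The insertion is cis-selective, so a separate base-mediated epimerisation would be needed to reach 12. It is also the asymmetric route most chemists would draw first for this ring system.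

**Alternative 3:** disconnection of C3–C3a and O1–C2 as a formal [3+2] cycloaddition. 2-Methoxy-1,4-benzoquinone (A5) would react with the protected sinapyl alkene A6 under a chiral titanium Lewis acid or a chiral Brønsted acid to give the dihydrobenzofuran-5-ol A7, whose C5 hydroxyl would become a triflate for coupling with 15. It was turned down on regiochemistry. The alkene attacks A5 at the carbon β to the carbonyl that is not deactivated by the methoxy group, which leads to the 6-methoxy isomer A8 and not to the 7-methoxy pattern of A7. The allylic oxygen of A6 also lowers the nucleophilicity of the alkene, and the enantioselective variants with precedent need stoichiometric chiral Lewis acid or quinone imines.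

Key step: step 6

**Assumptions.** Compounds 1, 5 and 13 are taken as commercially available. (S)-t-BuPyOX is assumed to deliver the aryl group to the face of chromone 4 that gives the (R) centre, by analogy with its sense of induction with cyclic enones; if the opposite sense were found, the (R)-ligand would be used.

## Steps

Step 1
Reactants: 1 1-(2-hydroxy-3-methoxyphenyl)ethan-1-one
Product: 2 1-(5-bromo-2-hydroxy-3-methoxyphenyl)ethan-1-one
Conditions: NBS (1.05 equiv), MeCN, 0 °C to rt
Reagents that add atoms: N-bromosuccinimide, O=C1CCC(=O)N1Br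
Why: Electrophilic aromatic bromination; the free phenol directs to its para position (both ortho positions are occupied) and the acetyl group reinforces this as a meta director. No stereocenter is formed.

Step 2
Reactants: 2 1-(5-bromo-2-hydroxy-3-methoxyphenyl)ethan-1-one
Product: 4 6-bromo-8-methoxy-4H-chromen-4-one, via enaminone 3 (not isolated)
Conditions: Me2NCH(OMe)2, toluene, 100 °C; then conc. HCl, CH2Cl2, 40 °C
Reagents that add atoms: N,N-dimethylformamide dimethyl acetal, COC(OC)N(C)C
Why: Condensation of the methyl ketone with the amide acetal gives enaminone 3; acid-promoted 6-endo-trig addition of the phenol with loss of dimethylamine closes the chromone (the standard enaminone route to chromones).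

Step 3
Reactants: 5 2,6-dimethoxy-4-(4,4,5,5-tetramethyl-1,3,2-dioxaborolan-2-yl)phenol
Product: 6 2,6-dimethoxy-4-(4,4,5,5-tetramethyl-1,3,2-dioxaborolan-2-yl)phenyl 2,2-dimethylpropanoate
Conditions: PivCl, Et3N, DMAP (cat.), CH2Cl2, 0 °C to rt
Reagents that add atoms: pivaloyl chloride, CC(C)(C)C(Cl)=O
Why: DMAP-catalysed O-acylation of the hindered phenol; the pivalate is electron-withdrawing and acid-stable for step 6 and is removed by hydride in step 10.

Step 4
Reactants: 6 2,6-dimethoxy-4-(4,4,5,5-tetramethyl-1,3,2-dioxaborolan-2-yl)phenyl 2,2-dimethylpropanoate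
Product: 7 [3,5-dimethoxy-4-(2,2-dimethylpropanoyloxy)phenyl]boronic acid
Conditions: NaIO4, NH4OAc, acetone/H2O (1:1), rt
Reagents that add atoms: water, O
Why: Hydrolysis of the boronate is driven by oxidative cleavage of the released pinacol with periodate, giving the free boronic acid needed for transmetalation in step 5; the hindered aryl pivalate is inert under these near-neutral conditions.

Step 5
Reactants: 4 6-bromo-8-methoxy-4H-chromen-4-one; 7 [3,5-dimethoxy-4-(2,2-dimethylpropanoyloxy)phenyl]boronic acid
Product: 8 4-[(2R)-6-bromo-8-methoxy-4-oxo-3,4-dihydro-2H-chromen-2-yl]-2,6-dimethoxyphenyl 2,2-dimethylpropanoate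
Conditions: Pd(OCOCF3)2 (5 mol %), (S)-t-BuPyOX (6 mol %), NH4PF6 (30 mol %), H2O (5 equiv), ClCH2CH2Cl, 60 °C
Reagents that add atoms: none
Why: Asymmetric conjugate addition of an arylboronic acid to a chromone catalysed by a cationic divalent palladium–pyridinooxazoline complex (transmetalation, enantio-determining insertion of C2=C3 into the Pd–aryl bond, protonolysis); the tert-butyl group of the ligand shields one face of the bound chromone so that the aryl group should add to the face that gives (R) at C2. The base-free medium avoids ring opening of the flavanone, and the aryl bromide is untouched because no zerovalent palladium is formed.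

Step 6
Reactants: 8 4-[(2R)-6-bromo-8-methoxy-4-oxo-3,4-dihydro-2H-chromen-2-yl]-2,6-dimethoxyphenyl 2,2-dimethylpropanoate
Product: 12 methyl (2R,3R)-5-bromo-2-[3,5-dimethoxy-4-(2,2-dimethylpropanoyloxy)phenyl]-7-methoxy-2,3-dihydro-1-benzofuran-3-carboxylate, via dimethyl ketal 9 (not isolated), via enol ether 10 (not isolated), via trans-3-iodanyl ketal 11 (not isolated)
Conditions: PhI(OAc)2 (1.2 equiv), conc. H2SO4 (cat.), HC(OMe)3, 0 °C to rt; aq. NaHCO3 work-up
Reagents that add atoms: trimethyl orthoformate, COC(OC)OC
Why: Acid and trimethyl orthoformate convert 8 through ketal 9 into enol ether 10, PhI(OAc)2 adds to C3 of 10 on the face opposite to the C2 aryl group, and methanol adds at C4 to give the 2,3-trans iodane 11. In the half-chair of 11 the equatorial C3–I bond lies antiperiplanar to the C4–C4a bond, so aryl carbon C4a shifts from C4 to C3 as iodobenzene leaves, and the dimethoxy-stabilised cation left at C4 loses a methyl group to acetate to give the methyl ester. The closest known reaction type is the oxidative ring contraction of flavanones to methyl trans-2-aryl-2,3-dihydrobenzofuran-3-carboxylates by trivalent iodine or Tl(NO3)3 in trimethyl orthoformate, a semipinacol-type 1,2-aryl shift. The dihydrofuran ring is not closed end to end but arises by contraction of the pyranone: the ipso carbon C4a attacks C3 in a 3-exo-tet fashion (bridged phenonium ion) and the C4–C4a bond opens. C2 is not touched and keeps its (R) arrangement; C3 is set by substrate control from C2, because anti delivery of iodine followed by migration with inversion places the ester carbon trans to the aryl group, which is also the thermodynamically preferred arrangement. The step needs migration of ring A in preference to a shift of the C2 aryl group (isoflavone formation) and to elimination (flavone formation); the two ketal oxygens make the cation of the ring A shift the best stabilised one, O1 ortho to C4a stabilises the phenonium ion, and the pivaloyloxy group makes the C2 aryl ring a poor migrating group and keeps the C2–O1 bond from ionising in acid. The bromine at C6 blocks the position para to O1 against electrophilic attack and is inert to the oxidant.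

Step 7
Reactants: 13 3,5-dihydroxybenzaldehyde
Product: 14 5-formyl-1,3-phenylene bis(2,2-dimethylpropanoate)
Conditions: PivCl (2.3 equiv), Et3N, DMAP (cat.), CH2Cl2, 0 °C to rt
Reagents that add atoms: pivaloyl chloride, CC(C)(C)C(Cl)=O
Why: Double O-acylation of the two phenols; the same protecting group as in 12 is used so that one final step removes all of them.

Step 8
Reactants: 14 5-formyl-1,3-phenylene bis(2,2-dimethylpropanoate)
Product: 15 5-ethenyl-1,3-phenylene bis(2,2-dimethylpropanoate)
Conditions: Ph3PCH3Br, KOt-Bu, THF, 0 °C; then 14, −78 to 0 °C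
Reagents that add atoms: methyltriphenylphosphonium bromide, C[P+](c1ccccc1)(c1ccccc1)c1ccccc1.[Br-]
Why: Wittig methylenation; at low temperature the unstabilised ylide reacts with the aldehyde far faster than with the hindered pivalates.

Step 9
Reactants: 12 methyl (2R,3R)-5-bromo-2-[3,5-dimethoxy-4-(2,2-dimethylpropanoyloxy)phenyl]-7-methoxy-2,3-dihydro-1-benzofuran-3-carboxylate; 15 5-ethenyl-1,3-phenylene bis(2,2-dimethylpropanoate)
Product: 16 methyl (2R,3R)-5-[(E)-2-[3,5-bis(2,2-dimethylpropanoyloxy)phenyl]ethenyl]-2-[3,5-dimethoxy-4-(2,2-dimethylpropanoyloxy)phenyl]-7-methoxy-2,3-dihydro-1-benzofuran-3-carboxylate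
Conditions: Pd2(dba)3 (2 mol %), [HP(t-Bu)3]BF4 (8 mol %), Cy2NMe (1.5 equiv), 1,4-dioxane, 50 °C
Reagents that add atoms: none
Why: Mizoroki–Heck reaction: oxidative addition of the electron-rich aryl bromide to the tri-tert-butylphosphine complex of zerovalent palladium, syn insertion at the terminal carbon of the styrene and syn β-hydride elimination give the (E)-stilbene. The mild temperature and hindered amine base should leave the pivalates and the C3 ester (already the more stable trans epimer) intact.

Step 10
Reactants: 16 methyl (2R,3R)-5-[(E)-2-[3,5-bis(2,2-dimethylpropanoyloxy)phenyl]ethenyl]-2-[3,5-dimethoxy-4-(2,2-dimethylpropanoyloxy)phenyl]-7-methoxy-2,3-dihydro-1-benzofuran-3-carboxylate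
Product: 17 gnetucleistol F, 5-[(E)-2-[(2R,3S)-2-(4-hydroxy-3,5-dimethoxyphenyl)-3-(hydroxymethyl)-7-methoxy-2,3-dihydro-1-benzofuran-5-yl]ethenyl]benzene-1,3-diol
Conditions: LiAlH4 (6 equiv), THF, −10 to 0 °C; aq. potassium sodium tartrate, then citric acid to pH 5
Reagents that add atoms: none
Why: Hydride reduction converts the methyl ester into the primary alcohol and cleaves the three aryl pivalates in one operation; the stilbene and the dihydrobenzofuran are inert to LiAlH4 at 0 °C. C2 and C3 are not touched because reduction of the ester should outpace enolisation (the C3 descriptor changes from R to S only through the change of substituent priorities).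

## Compound list

1 | 1-(2-hydroxy-3-methoxyphenyl)ethan-1-one | CC(=O)c1cccc(OC)c1O | starting material
2 | 1-(5-bromo-2-hydroxy-3-methoxyphenyl)ethan-1-one | CC(=O)c1cc(Br)cc(OC)c1O | intermediate
3 | (E)-1-(5-bromo-2-hydroxy-3-methoxyphenyl)-3-(dimethylamino)prop-2-en-1-one | CN(C)/C=C/C(=O)c1cc(Br)cc(OC)c1O | intermediate
4 | 6-bromo-8-methoxy-4H-chromen-4-one | COc1cc(Br)cc2c(=O)ccoc12 | intermediate
5 | 2,6-dimethoxy-4-(4,4,5,5-tetramethyl-1,3,2-dioxaborolan-2-yl)phenol | COc1cc(B2OC(C)(C)C(C)(C)O2)cc(OC)c1O | starting material
6 | 2,6-dimethoxy-4-(4,4,5,5-tetramethyl-1,3,2-dioxaborolan-2-yl)phenyl 2,2-dimethylpropanoate | COc1cc(B2OC(C)(C)C(C)(C)O2)cc(OC)c1OC(=O)C(C)(C)C | intermediate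
7 | [3,5-dimethoxy-4-(2,2-dimethylpropanoyloxy)phenyl]boronic acid | COc1cc(B(O)O)cc(OC)c1OC(=O)C(C)(C)C | intermediate
8 | 4-[(2R)-6-bromo-8-methoxy-4-oxo-3,4-dihydro-2H-chromen-2-yl]-2,6-dimethoxyphenyl 2,2-dimethylpropanoate | O=C1C[C@H](c2cc(OC)c(OC(=O)C(C)(C)C)c(OC)c2)Oc2c(OC)cc(Br)cc12 | intermediate
9 | 4-[(2R)-6-bromo-4,4,8-trimethoxy-3,4-dihydro-2H-chromen-2-yl]-2,6-dimethoxyphenyl 2,2-dimethylpropanoate (dimethyl ketal) | COC1(OC)C[C@H](c2cc(OC)c(OC(=O)C(C)(C)C)c(OC)c2)Oc2c(OC)cc(Br)cc12 | intermediate
10 | 4-[(2R)-6-bromo-4,8-dimethoxy-2H-chromen-2-yl]-2,6-dimethoxyphenyl 2,2-dimethylpropanoate (enol ether) | COC1=C[C@H](c2cc(OC)c(OC(=O)C(C)(C)C)c(OC)c2)Oc2c(OC)cc(Br)cc12 | intermediate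
11 | 4-[(2S,3S)-3-[acetoxy(phenyl)-λ3-iodanyl]-6-bromo-4,4,8-trimethoxy-3,4-dihydro-2H-chromen-2-yl]-2,6-dimethoxyphenyl 2,2-dimethylpropanoate (2,3-trans; C2 spatially unchanged from 8, descriptor changed by priority only) | COC1(OC)[C@@H](I(OC(C)=O)c3ccccc3)[C@H](c3cc(OC)c(OC(=O)C(C)(C)C)c(OC)c3)Oc2c(OC)cc(Br)cc12 | intermediate
12 | methyl (2R,3R)-5-bromo-2-[3,5-dimethoxy-4-(2,2-dimethylpropanoyloxy)phenyl]-7-methoxy-2,3-dihydro-1-benzofuran-3-carboxylate (trans) | COc1cc([C@@H]2Oc3c(OC)cc(Br)cc3[C@H]2C(=O)OC)cc(OC)c1OC(=O)C(C)(C)C | intermediate
13 | 3,5-dihydroxybenzaldehyde | O=Cc1cc(O)cc(O)c1 | starting material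
14 | 5-formyl-1,3-phenylene bis(2,2-dimethylpropanoate) | O=Cc1cc(OC(=O)C(C)(C)C)cc(OC(=O)C(C)(C)C)c1 | intermediate
15 | 5-ethenyl-1,3-phenylene bis(2,2-dimethylpropanoate) | C=Cc1cc(OC(=O)C(C)(C)C)cc(OC(=O)C(C)(C)C)c1 | intermediate
16 | methyl (2R,3R)-5-[(E)-2-[3,5-bis(2,2-dimethylpropanoyloxy)phenyl]ethenyl]-2-[3,5-dimethoxy-4-(2,2-dimethylpropanoyloxy)phenyl]-7-methoxy-2,3-dihydro-1-benzofuran-3-carboxylate | COc1cc([C@@H]2Oc3c(OC)cc(/C=C/c4cc(OC(=O)C(C)(C)C)cc(OC(=O)C(C)(C)C)c4)cc3[C@H]2C(=O)OC)cc(OC)c1OC(=O)C(C)(C)C | intermediate
17 | gnetucleistol F, 5-[(E)-2-[(2R,3S)-2-(4-hydroxy-3,5-dimethoxyphenyl)-3-(hydroxymethyl)-7-methoxy-2,3-dihydro-1-benzofuran-5-yl]ethenyl]benzene-1,3-diol | COc1cc([C@@H]2Oc3c(OC)cc(/C=C/c4cc(O)cc(O)c4)cc3[C@H]2CO)cc(OC)c1O | target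

## Step count and least certain steps

Total: 10 steps. Longest linear sequence: 6 steps (steps 1, 2, 5, 6, 9, 10).

**Step 6 (key step).** The most likely failure is loss of selectivity in the migration: a shift of the C2 aryl group from C2 to C3, or elimination from the iodane to the flavone, could compete with the ring A shift. Partial erosion of enantiopurity by acid-mediated opening of the pyranone ring before the enol ether forms is also possible. The fallback replaces the iodine-mediated shift by a Wolff ring contraction and sets out from 8. Heating 8 with Me2NCH(OMe)2 in toluene, without strong base, should give the 3-(dimethylaminomethylidene)flavanone F1. Diazo transfer with methanesulfonyl azide in MeCN should give the 3-diazoflavanone F2. Irradiation at 365 nm in methanol should trigger the Wolff rearrangement, in which C4a migrates from C4 to the carbene carbon C3, and methanol should trap the ketene to give 12 together with its cis C3 epimer F3. Brief treatment of the mixture with DBU in CH2Cl2 should equilibrate F3 to the more stable trans ester, and the route is rejoined at 12.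

**Step 5.** Insufficient facial discrimination with the 8-methoxy chromone, or slow transmetalation and competing protodeboronation of the trisubstituted boronic acid, could give low enantiopurity or low conversion. The fallback sets out from 4 and 7. Addition with an achiral catalyst (Pd(OCOCF3)2 with 2,2'-bipyridine, otherwise as in step 5) should give the racemic flavanone F4. Kinetic resolution by asymmetric transfer hydrogenation with RuCl(p-cymene)[(S,S)-TsDPEN] and HCO2H/Et3N is expected to reduce the (S)-ketone faster, by hydride delivery anti to the aryl group, to the cis-flavan-4-ol F5. The unreacted ketone is separated by chromatography and the route is rejoined at 8, at the cost of half the material.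

**Step 9.** Slow oxidative addition of the electron-rich aryl bromide, or amine-induced deprotonation at C3 followed by β-elimination of the O1 phenoxide (ring opening), could lower the yield or the stereochemical integrity. The fallback replaces the Heck reaction by a Suzuki–Miyaura coupling and sets out from 14. Boron-Wittig olefination of 14 with bis(pinacolboryl)methane and lithium 2,2,6,6-tetramethylpiperidide in THF at −78 °C should give the (E)-styrylboronate F6. Coupling of F6 with 12 (PdCl2(dppf), K3PO4, 1,4-dioxane/H2O, 50 °C) should give 16, where the route is rejoined.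

**Step 10.** Enolisation of the C3 ester by the basic hydride with ring opening, incomplete cleavage of the hindered syringyl pivalate, or opening of the C2–O1 bond through the para-phenoxide during a prolonged reaction could all reduce the yield. The fallback moves the hydride step to a simpler substrate and ends with a mild transesterification; it sets out from 12. LiAlH4 reduction of 12 should give the bromo phenol alcohol F7, which no longer has an acidic C3–H. A Mizoroki–Heck reaction of F7 with 15 under the conditions of step 9 should give the stilbene bis(pivalate) F8. K2CO3 in methanol at 0 °C should then remove the two remaining pivalates, and the route is rejoined at 17.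

## Further compounds

F1 | step 6 | 4-[(2S,3E)-6-bromo-3-(dimethylaminomethylidene)-8-methoxy-4-oxo-3,4-dihydro-2H-chromen-2-yl]-2,6-dimethoxyphenyl 2,2-dimethylpropanoate (C2 spatially as in 8) | CN(C)/C=C1\[C@H](c2cc(OC)c(OC(=O)C(C)(C)C)c(OC)c2)Oc2c(OC)cc(Br)cc2C1=O
F2 | step 6 | 4-[(2S)-6-bromo-3-diazo-8-methoxy-4-oxo-3,4-dihydro-2H-chromen-2-yl]-2,6-dimethoxyphenyl 2,2-dimethylpropanoate (C2 spatially as in 8) | [N-]=[N+]=C1[C@H](c2cc(OC)c(OC(=O)C(C)(C)C)c(OC)c2)Oc2c(OC)cc(Br)cc2C1=O
F3 | step 6 | methyl (2R,3S)-5-bromo-2-[3,5-dimethoxy-4-(2,2-dimethylpropanoyloxy)phenyl]-7-methoxy-2,3-dihydro-1-benzofuran-3-carboxylate (cis epimer of 12) | COc1cc([C@@H]2Oc3c(OC)cc(Br)cc3[C@@H]2C(=O)OC)cc(OC)c1OC(=O)C(C)(C)C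
F4 | step 5 | racemic 4-(6-bromo-8-methoxy-4-oxo-3,4-dihydro-2H-chromen-2-yl)-2,6-dimethoxyphenyl 2,2-dimethylpropanoate | O=C1CC(c2cc(OC)c(OC(=O)C(C)(C)C)c(OC)c2)Oc2c(OC)cc(Br)cc12
F5 | step 5 | 4-[(2S,4S)-6-bromo-4-hydroxy-8-methoxy-3,4-dihydro-2H-chromen-2-yl]-2,6-dimethoxyphenyl 2,2-dimethylpropanoate (2,4-cis) | O[C@H]1C[C@@H](c2cc(OC)c(OC(=O)C(C)(C)C)c(OC)c2)Oc2c(OC)cc(Br)cc12
F6 | step 9 | 5-[(E)-2-(4,4,5,5-tetramethyl-1,3,2-dioxaborolan-2-yl)ethenyl]-1,3-phenylene bis(2,2-dimethylpropanoate) | CC(C)(C)C(=O)Oc1cc(/C=C/B2OC(C)(C)C(C)(C)O2)cc(OC(=O)C(C)(C)C)c1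
F7 | step 10 | 4-[(2R,3S)-5-bromo-3-(hydroxymethyl)-7-methoxy-2,3-dihydro-1-benzofuran-2-yl]-2,6-dimethoxyphenol | COc1cc([C@@H]2Oc3c(OC)cc(Br)cc3[C@H]2CO)cc(OC)c1O
F8 | step 10 | 5-[(E)-2-[(2R,3S)-2-(4-hydroxy-3,5-dimethoxyphenyl)-3-(hydroxymethyl)-7-methoxy-2,3-dihydro-1-benzofuran-5-yl]ethenyl]-1,3-phenylene bis(2,2-dimethylpropanoate) | COc1cc([C@@H]2Oc3c(OC)cc(/C=C/c4cc(OC(=O)C(C)(C)C)cc(OC(=O)C(C)(C)C)c4)cc3[C@H]2CO)cc(OC)c1O
A1 | alternative 1 | sinapyl alcohol, 4-[(E)-3-hydroxyprop-1-enyl]-2,6-dimethoxyphenol | COc1cc(/C=C/CO)cc(OC)c1O
A2 | alternative 1 | isorhapontigenin, 5-[(E)-2-(4-hydroxy-3-methoxyphenyl)ethenyl]benzene-1,3-diol | COc1cc(/C=C/c2cc(O)cc(O)c2)ccc1O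
A3 | alternative 1 | racemic quinone methide from β–5 coupling, 4-[2-[5-[(E)-2-(3,5-dihydroxyphenyl)ethenyl]-2-hydroxy-3-methoxyphenyl]-3-hydroxypropylidene]-2,6-dimethoxycyclohexa-2,5-dien-1-one | COC1=CC(=CC(CO)c2cc(/C=C/c3cc(O)cc(O)c3)cc(OC)c2O)C=C(OC)C1=O
A4 | alternative 2 | methyl 2-[5-bromo-2-[[3,5-dimethoxy-4-(2,2-dimethylpropanoyloxy)phenyl]methoxy]-3-methoxyphenyl]-2-diazoacetate | COC(=O)C(=[N+]=[N-])c1cc(Br)cc(OC)c1OCc1cc(OC)c(OC(=O)C(C)(C)C)c(OC)c1
A5 | alternative 3 | 2-methoxy-1,4-benzoquinone | COC1=CC(=O)C=CC1=O
A6 | alternative 3 | 4-[(E)-3-[tert-butyl(dimethyl)silyl]oxyprop-1-enyl]-2,6-dimethoxyphenyl 2,2-dimethylpropanoate | COc1cc(/C=C/CO[Si](C)(C)C(C)(C)C)cc(OC)c1OC(=O)C(C)(C)C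
A7 | alternative 3 | 4-[(2R,3S)-3-[[tert-butyl(dimethyl)silyl]oxymethyl]-5-hydroxy-7-methoxy-2,3-dihydro-1-benzofuran-2-yl]-2,6-dimethoxyphenyl 2,2-dimethylpropanoate | COc1cc([C@@H]2Oc3c(OC)cc(O)cc3[C@H]2CO[Si](C)(C)C(C)(C)C)cc(OC)c1OC(=O)C(C)(C)C
A8 | alternative 3 | 4-[(2R,3S)-3-[[tert-butyl(dimethyl)silyl]oxymethyl]-5-hydroxy-6-methoxy-2,3-dihydro-1-benzofuran-2-yl]-2,6-dimethoxyphenyl 2,2-dimethylpropanoate (regioisomer of A7) | COc1cc([C@@H]2Oc3cc(OC)c(O)cc3[C@H]2CO[Si](C)(C)C(C)(C)C)cc(OC)c1OC(=O)C(C)(C)C
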